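## Analysis of the target

The target has five benzene rings, here called A to E. Ring A is the 4-hydroxy-3-methoxybenzoyl group. Ring B is the central guaiacyl ring, with the keto-alcohol chain at C5 and the furofuran at C1. Ring D is the benzene ring of the 2,3-dihydrobenzofuran and ring E its 2-aryl group. Rings B and D are joined by a 3,7-dioxabicyclo[3.3.0]octane (furofuran) with carbons C7, C8, C9 on the ring B side and C7′, C8′, C9′ on the ring D side.

There are seven stereocentres in three groups too far apart to control one another. The furofuran is cis-fused with both aryl groups exo (C7 S, C8 R, C8′ R, C7′ S). The dihydrobenzofuran is cis (C2 S, C3 S), the less stable arrangement. The α-carbon of the ketone is S.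

The α-carbon is benzylic, next to an aryl ketone and β to a hydroxyl. Base or acid can epimerise it, cause retro-aldol loss of the CH2OH carbon or dehydration, and, with the ortho phenol of ring B, cyclodehydration to a benzofuran. The ketone must therefore appear late and the last steps must be neutral.

The benzylic ether carbons C7, C7′ and C2 each carry an aryl group with a para oxygen. Acid ionises them, which would turn the cis dihydrobenzofuran into the trans isomer and scramble the furofuran, so acid is excluded once these rings exist.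

The strategy rests on ring D. Its carbons C7, C7a and C3a carry OMe, the ring oxygen and the C3 carbon side by side, and C5, para to the oxygen, carries the furofuran. Ring B has the same pattern (OMe at C3, OH at C4, the chain at C5, the furofuran at C1 para to the hydroxyl). An aryne flanked by the methoxy group can take up a carbon arm at the remote terminus and an acyl group, later turned into the oxygen, at the near one in a single operation.

## Retrosynthetic reasoning

**38 back to 35.** The three phenols are freed last, by hydrogenolysis of tribenzyl ether 37, because that is neutral and leaves the labile α-carbon alone. The ketone of 37 is taken back to the benzylic alcohol of triol 36, so that through the whole assembly the α-carbon sits between two sp3 carbons and cannot enolise. Triol 36 comes from the tris-silyl ether 35.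

**35 back to 33.** In the furofuran the C8–C8′ bond and the C7–O bond are cut, and the C9′–O bond is traced to an epoxide. This leads to epoxy allyl ether 33, in which C7′ is the only stereocentre of the future bicycle. A radical at C8′ has to close onto the alkene and the benzylic position C7 has to be captured by the oxygen on C9′. Cutting here rather than at the two benzylic C–O bonds avoids an acid-mediated closure of a tetraol, and C7′ can then dictate C8′, C8 and C7. Alkene 33 comes from alkyne 32 by semi-hydrogenation and epoxide 32 from the terminal alkene of 31. The alkyne is kept until after the epoxidation so that only one alkene is present when the peracid is used.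

**31 back to 17 and 29.** The C7′–O bond is cut. An enantioselective allylic etherification joins allylic carbonate 17 (ring D/E half) with propargylic alcohol 29 (ring A/B half). This is the convergent union, and it creates C7′ under catalyst control.

**17 and 29 back to the aryl bromides.** The three-carbon arms are removed at the aryl–carbon bonds. Carbonate 17 comes from allylic alcohol 16, made from bromide 14 and stannane 15. Alcohol 29 comes from bromide 27 and alkyne 28. The bromine sits para to the ring oxygen in both halves.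

**14 back to 8 and 9.** Silyl ether 14 comes from alcohol 13 and ester 12. In 12 the C2–C3 bond is cut: a carbene at C3, generated from diazo ester 11, inserts into the benzylic C–H bond of the ring E benzyl ether. This closes the ring and sets both centres cis under catalyst control. Diazo ester 11 comes from arylacetate 10, the ether of phenol 8 with benzylic alcohol 9.

**27 back to 8 and 23.** Bis-silyl ether 27 comes from diol 26 and aldol adduct 25. The bond between the α-carbon and the carbinol carbon is cut: a syn-aldol reaction of imide 22 with aldehyde 23 sets the α-carbon through auxiliary 20. Imide 22 comes from acid 19, ester 18 and again phenol 8.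

**8 back to 5.** Both halves thus meet in bromophenol 8. Its bromine is put in last, para to the free hydroxyl of 7, where both ortho positions are blocked. It is not carried through the aryne step because an ortho-silyl aryl triflate bearing bromine would need a directed lithiation next to an aryl bromide. Phenol 7 comes from aryl acetate 6, and 6 from aryl methyl ketone 5 by oxygen insertion with aryl migration.

**5 back to 1 and 2.** The aryl–CH2 bond and the aryl–acetyl bond of 5 are cut together. The aryne from silyl triflate 1 inserts into the C–C bond of ketoester 2. The methoxy group of 1 decides which aryne carbon receives the carbon arm. One step builds the three neighbouring substituents shared by rings B and D, and 1 is a catalogue compound.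

## Alternatives that were turned down

**Alternative 1:** The furofuran is traced to the all-trans cyclobutane A1. The bond between the two future ring-fusion carbons and the bond between the two aryl-bearing carbons are cut, giving the ring D cinnamoyl imidazole A2 and the ring B cinnamyl silyl ether A3. Forward, A2 and A3 combine in a crossed [2+2] cycloaddition under visible light on a chiral Lewis acid. Later the acyl group is reduced and the strained diaryl bond is opened oxidatively so that the two hydroxymethyl arms close both tetrahydrofuran rings.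

- **For:** C8–C8′ is made between two fragments in one catalytic, enantioselective step, which is more direct than any tethered closure. Ring strain pays for the later opening.
- **Against:** Two different styrene-type alkenes must pair crosswise and head to head, in competition with homodimerisation and E/Z isomerisation. Two of the four new stereocentres are destroyed again. The oxidant that opens A1 must single out one electron-rich diarylethane unit among four electron-rich rings and a cis dihydrobenzofuran. The keto-alcohol chain would have to be attached late at a bromine next to a benzyloxy group, with no good way to set the enolisable α-carbon.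
- **Comparison:** On convergence at C8–C8′ this alternative is stronger. The chosen route instead controls all four furofuran centres from one ether carbon, sets the α-carbon early with an auxiliary, and draws both trisubstituted rings from one intermediate. Alternative 1 leaves the origin of ring D open.

**Alternative 2:** The C2–C3 bond of the dihydrobenzofuran ester A4 is cut, leading to the diazo ester A5. Forward, a divalent rhodium carboxylate catalyst turns A5 into a carbene that inserts into the benzylic C–H bond and closes the oxygen ring cis.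

- **For:** Both ring stereocentres come from one catalytic step of a well-studied type, and the less stable cis isomer is the kinetic product.
- **Against as the organising idea:** It says nothing about where the arene of A5, with its acetate arm, oxygen, methoxy group and bromine in fixed positions, comes from. A classical answer (allylation, Claisen rearrangement, oxidative cleavage, esterification) is longer and serves ring D only.
- **Comparison:** A4 and A5 are the same compounds as 12 and 11, so on the stereochemical event the two strategies are equal, and the alternative needs no aryne precursor. The chosen strategy adds a one-step, regiodefined construction of the arene and uses it twice, for ring D and for ring B.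

**Alternative 3:** The two benzylic C–O bonds of furofuran A6 are cut, leading to the threo dibenzylbutane-1,4-diol A7. Forward, a high-potential quinone oxidant removes hydride from the two benzylic CH2 groups in turn and each cation is caught by the remote hydroxyl.

- **For:** Diols of this type are easy to make enantiopure, since only C8 and C8′ need to be set. No carbinol centres have to be controlled, and both rings form in one flask.
- **Against:** The oxidant must choose two benzylic CH2 groups over the benzylic C–H bonds at C2 and C3 of the dihydrobenzofuran and over the furofuran C–H bonds of the product. That forces a free phenol on ring B and a sulfonate on ring E. The exo or endo position of each aryl group depends on the closure of a free cation, and a 2,5-diaryl tetrahydrofuran can form instead. Ring B again ends as a bromophenol, so the keto-alcohol chain and its stereocentre remain to be built on the finished core.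
- **Comparison:** This alternative is shorter in the furofuran sector. The chosen route avoids cationic intermediates at C7′ and C8 to C8′, and has the A/B chain complete before the halves are joined.

Key step: step 1

Remark on the chemistry: the sense of induction of Rh2(R-PTTL)4 in step 7 and of the (Sa,S,S) ligand in step 19 is taken as drawn; should either be opposite, the mirror-image catalyst or ligand is used and nothing else changes.

Shorthand in names: TBS = tert-butyldimethylsilyl, Bn = benzyl.
- "D-aryl" = (2S,3S)-2-[4-(benzyloxy)-3-methoxyphenyl]-3-[(TBS-oxy)methyl]-7-methoxy-2,3-dihydro-1-benzofuran-5-yl.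
- "B-aryl" = 4-(benzyloxy)-3-methoxy-5-{(1R,2S)-1-[4-(benzyloxy)-3-methoxyphenyl]-1,3-bis(TBS-oxy)propan-2-yl}phenyl.

## Route

Step 1
Reactants: 1 3-methoxy-2-(trimethylsilyl)phenyl trifluoromethanesulfonate; 2 methyl acetoacetate
Product: 5 methyl 2-(2-acetyl-3-methoxyphenyl)acetate, via 3-methoxybenzyne 3 (not isolated), via cesium benzocyclobutenoxide 4 (not isolated)
Conditions: CsF (2.5 equiv), MeCN, 80 °C
Reagents that add atoms: none
Why: Fluoride attacks silicon and triflate leaves, releasing aryne 3; the cesium enolate of 2 adds through carbon to the aryne carbon remote from the methoxy group, which is the more distorted terminus and leaves the aryl anion next to the inductively stabilising C–O bond. That anion adds to the ketone carbonyl in a 4-exo-trig closure to give cyclobutenoxide 4, and strain then breaks the former α-carbon–carbonyl bond to an ester-stabilised benzylic anion that is protonated. The net result is insertion of the two aryne carbons into the C–C σ bond, placing CH2CO2Me at the future C3a and acetyl at the future oxygen-bearing carbon. The closest known reaction is the fluoride-triggered acyl-alkylation of arynes by β-ketoesters, which includes this methoxy-substituted aryne. The four-membered ring is the only ring closed and it is opened again; no stereocentre is formed. The step needs regioselectivity at the unsymmetrical aryne, which the methoxy group secures, and C-arylation followed by fragmentation rather than simple α-arylation, which hot MeCN with the weakly paired cesium enolate favours.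

Step 2
Reactants: 5 methyl 2-(2-acetyl-3-methoxyphenyl)acetate
Product: 6 methyl 2-(2-acetoxy-3-methoxyphenyl)acetate
Conditions: mCPBA, CF3CO2H (cat.), CH2Cl2, 0 °C → rt
Reagents that add atoms: 3-chloroperbenzoic acid (mCPBA), OOC(=O)c1cccc(Cl)c1
Why: Baeyer–Villiger oxidation; the electron-rich aryl group, twisted out of conjugation by its two ortho substituents, migrates in preference to methyl, so the acetyl carbon is exchanged for oxygen exactly where ring D and ring B need it.

Step 3
Reactants: 6 methyl 2-(2-acetoxy-3-methoxyphenyl)acetate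
Product: 7 methyl 2-(2-hydroxy-3-methoxyphenyl)acetate
Conditions: K2CO3, MeOH, 0 °C; aq. NH4Cl
Reagents that add atoms: none
Why: Methanolysis of the aryl acetate, which is far more electrophilic than the methyl ester; exchange at the methyl ester is degenerate, and neutral work-up avoids lactonisation to the benzofuranone.

Step 4
Reactants: 7 methyl 2-(2-hydroxy-3-methoxyphenyl)acetate
Product: 8 methyl 2-(5-bromo-2-hydroxy-3-methoxyphenyl)acetate
Conditions: NBS, MeCN, −10 → 0 °C
Reagents that add atoms: N-bromosuccinimide, BrN1C(=O)CCC1=O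
Why: Electrophilic aromatic bromination; the hydroxyl is the strongest director and both its ortho positions are occupied, so bromine enters para to it, at the carbon that will carry the furofuran in both rings.

Step 5
Reactants: 8 methyl 2-(5-bromo-2-hydroxy-3-methoxyphenyl)acetate; 9 [4-(benzyloxy)-3-methoxyphenyl]methanol
Product: 10 methyl 2-(2-{[4-(benzyloxy)-3-methoxyphenyl]methoxy}-5-bromo-3-methoxyphenyl)acetate
Conditions: PPh3, DIAD, THF, 0 °C → rt
Reagents that add atoms: none
Why: Mitsunobu etherification of the phenol with a primary benzylic alcohol; it attaches the ring E unit without an unstable electron-rich benzyl halide and without base strong enough to touch the ester.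

Step 6
Reactants: 10 methyl 2-(2-{[4-(benzyloxy)-3-methoxyphenyl]methoxy}-5-bromo-3-methoxyphenyl)acetate
Product: 11 methyl 2-(2-{[4-(benzyloxy)-3-methoxyphenyl]methoxy}-5-bromo-3-methoxyphenyl)-2-diazoacetate
Conditions: p-ABSA, DBU, MeCN, 0 °C → rt
Reagents that add atoms: 4-acetamidobenzenesulfonyl azide (p-ABSA), CC(=O)Nc1ccc(cc1)S(=O)(=O)N=[N+]=[N-]
Why: Regitz diazo transfer to the benzylic ester position, the standard entry to aryldiazoacetates.

Step 7
Reactants: 11 methyl 2-(2-{[4-(benzyloxy)-3-methoxyphenyl]methoxy}-5-bromo-3-methoxyphenyl)-2-diazoacetate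
Product: 12 methyl (2S,3R)-2-[4-(benzyloxy)-3-methoxyphenyl]-5-bromo-7-methoxy-2,3-dihydro-1-benzofuran-3-carboxylate (cis)
Conditions: Rh2(R-PTTL)4 [dirhodium tetrakis(N-phthaloyl-(R)-tert-leucinate)] (1 mol %), toluene, −60 °C
Reagents that add atoms: none
Why: Intramolecular 1,5 C–H insertion of the rhodium carbene into the benzylic ether C–H bond of the ring E benzyl group, the bond best activated (oxygen and aryl) and the only one within reach of a five-membered transition state. Dirhodium phthalimido-tert-leucinate catalysts are known to give the cis 2-aryl-3-carboxylate from this substrate class, the chiral wall of the catalyst setting C2 (S) and C3 (R) in one concerted step. Low temperature and the absence of base keep the kinetic cis ester from epimerising.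

Step 8
Reactants: 12 methyl (2S,3R)-2-[4-(benzyloxy)-3-methoxyphenyl]-5-bromo-7-methoxy-2,3-dihydro-1-benzofuran-3-carboxylate
Product: 13 [(2S,3S)-2-[4-(benzyloxy)-3-methoxyphenyl]-5-bromo-7-methoxy-2,3-dihydro-1-benzofuran-3-yl]methanol (cis)
Conditions: i-Bu2AlH, CH2Cl2, −78 → −40 °C; aq. KNaC4H4O6
Reagents that add atoms: none
Why: Ester reduction with a Lewis acidic, non-basic hydride, so that C3 is never enolised; once the carboxyl carbon is CH2OH the cis relationship is fixed (the descriptor at C3 changes only through the priority rules).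

Step 9
Reactants: 13 [(2S,3S)-2-[4-(benzyloxy)-3-methoxyphenyl]-5-bromo-7-methoxy-2,3-dihydro-1-benzofuran-3-yl]methanol
Product: 14 (2S,3S)-2-[4-(benzyloxy)-3-methoxyphenyl]-5-bromo-3-[(TBS-oxy)methyl]-7-methoxy-2,3-dihydro-1-benzofuran (D-aryl bromide)
Conditions: TBSCl, imidazole, DMF, rt
Reagents that add atoms: tert-butyldimethylsilyl chloride, CC(C)(C)[Si](C)(C)Cl
Why: Silylation of the primary alcohol; the silyl ether survives organometallic, radical and hydrogenation steps and is removed by fluoride before the ketone exists.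

Step 10
Reactants: 14 D-aryl bromide; 15 (E)-3-(tributylstannyl)prop-2-en-1-ol
Product: 16 (E)-3-(D-aryl)prop-2-en-1-ol
Conditions: Pd(PPh3)4 (5 mol %), toluene, 100 °C
Reagents that add atoms: none
Why: Stille coupling; the alkenyl group is transferred with retention of the E geometry and the free hydroxyl is tolerated, so the cinnamyl alcohol is reached in one step from the bromide.

Step 11
Reactants: 16 (E)-3-(D-aryl)prop-2-en-1-ol
Product: 17 tert-butyl (E)-3-(D-aryl)prop-2-en-1-yl carbonate
Conditions: n-BuLi, THF, −78 °C; Boc2O, −78 → 0 °C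
Reagents that add atoms: di-tert-butyl dicarbonate, CC(C)(C)OC(=O)OC(=O)OC(C)(C)C
Why: O-Acylation of the lithium alkoxide gives the allylic tert-butyl carbonate, a leaving group whose tert-butoxide does not compete as a nucleophile in step 19.

Step 12
Reactants: 8 methyl 2-(5-bromo-2-hydroxy-3-methoxyphenyl)acetate
Product: 18 methyl 2-[2-(benzyloxy)-5-bromo-3-methoxyphenyl]acetate
Conditions: BnBr, K2CO3, DMF, rt
Reagents that add atoms: benzyl bromide, BrCc1ccccc1
Why: Williamson O-benzylation of the phenoxide; carbonate is too weak to deprotonate the ester CH2.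

Step 13
Reactants: 18 methyl 2-[2-(benzyloxy)-5-bromo-3-methoxyphenyl]acetate
Product: 19 2-[2-(benzyloxy)-5-bromo-3-methoxyphenyl]acetic acid
Conditions: LiOH, THF/MeOH/H2O, rt; then 1 M HCl
Reagents that add atoms: lithium hydroxide, [Li+].[OH-]
Why: Saponification of the methyl ester; nothing else in the molecule is sensitive to hydroxide.

Step 14
Reactants: 19 2-[2-(benzyloxy)-5-bromo-3-methoxyphenyl]acetic acid; 20 (R)-4-benzyl-1,3-oxazolidin-2-one
Product: 22 (R)-4-benzyl-3-{2-[2-(benzyloxy)-5-bromo-3-methoxyphenyl]acetyl}-1,3-oxazolidin-2-one, via mixed pivalic anhydride 21 (not isolated)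
Conditions: t-BuCOCl, Et3N, THF, −20 °C; then LiCl, 20, rt
Reagents that add atoms: none
Why: N-Acylation of the oxazolidinone by the mixed anhydride, attacked at the unhindered arylacetyl carbonyl; LiCl makes the oxazolidinone nucleophilic enough without a strong base.

Step 15
Reactants: 22 (R)-4-benzyl-3-{2-[2-(benzyloxy)-5-bromo-3-methoxyphenyl]acetyl}-1,3-oxazolidin-2-one; 23 4-(benzyloxy)-3-methoxybenzaldehyde
Product: 25 (R)-4-benzyl-3-{(2R,3R)-2-[2-(benzyloxy)-5-bromo-3-methoxyphenyl]-3-[4-(benzyloxy)-3-methoxyphenyl]-3-hydroxypropanoyl}-1,3-oxazolidin-2-one, via dibutylboron enolate 24 (not isolated)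
Conditions: Bu2BOTf, i-Pr2NEt, CH2Cl2, −78 → 0 °C; 23, −78 → 0 °C; pH 7 buffer, MeOH, H2O2
Reagents that add atoms: none
Why: Evans syn-aldol reaction: the Z boron enolate 24 reacts through a closed chair transition state on the face away from the benzyl group of the (R)-auxiliary and gives the (2R,3R) syn adduct. The α-carbon set here becomes the α-carbon of the final ketone; the carbinol centre is later oxidised away, so only the α-carbon matters.

Step 16
Reactants: 25 aldol adduct
Product: 26 (1R,2S)-1-[4-(benzyloxy)-3-methoxyphenyl]-2-[2-(benzyloxy)-5-bromo-3-methoxyphenyl]propane-1,3-diol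
Conditions: LiBH4, H2O (1 equiv), Et2O/THF, 0 °C
Reagents that add atoms: none
Why: Reductive removal of the auxiliary; the imide carbonyl is reduced at 0 °C fast enough to outrun retro-aldol cleavage, and 20 is recovered. The α-carbon keeps its geometry and becomes S only because the reduced carbon now ranks below the carbinol carbon.

Step 17
Reactants: 26 diol
Product: 27 bis(TBS) ether of 26 (B-aryl bromide)
Conditions: TBSOTf, 2,6-lutidine, CH2Cl2, −78 → 0 °C
Reagents that add atoms: tert-butyldimethylsilyl trifluoromethanesulfonate, CC(C)(C)[Si](C)(C)OS(=O)(=O)C(F)(F)F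
Why: Silylation of both hydroxyls with the reactive triflate under buffered conditions, so that the hindered, ionisable benzylic alcohol is protected without acid.

Step 18
Reactants: 27 B-aryl bromide; 28 prop-2-yn-1-ol
Product: 29 3-(B-aryl)prop-2-yn-1-ol
Conditions: Pd(PhCN)2Cl2 (3 mol %), P(t-Bu)3 (6 mol %), CuI (2 mol %), i-Pr2NH, dioxane, rt
Reagents that add atoms: none
Why: Sonogashira coupling; the bulky electron-rich phosphine lets the electron-rich aryl bromide undergo oxidative addition at room temperature, and the free propargylic hydroxyl is tolerated.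

Step 19
Reactants: 17 tert-butyl (E)-3-(D-aryl)prop-2-en-1-yl carbonate; 29 3-(B-aryl)prop-2-yn-1-ol
Product: 31 (1S)-1-(D-aryl)prop-2-en-1-yl 3-(B-aryl)prop-2-yn-1-yl ether, via copper alkoxide 30 (not isolated)
Conditions: 29, n-BuLi, THF, −78 → 0 °C; CuI; then 17, [Ir(cod)Cl]2 (2 mol %), (Sa)-O,O′-(1,1′-binaphthyl-2,2′-diyl) N,N-bis[(S)-1-phenylethyl]phosphoramidite (4 mol %), THF, rt
Reagents that add atoms: none
Why: Iridium-catalysed asymmetric allylic etherification: the monovalent iridium phosphoramidite complex ionises the carbonate to an aryl-substituted allyl complex, and copper alkoxide 30 attacks its substituted terminus to give the branched ether, the ligand fixing the new centre C7′ as S. The released tert-butoxide is too hindered to compete, and aryl-substituted allylic carbonates with aliphatic copper alkoxides are the established substrate class for this reaction.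

Step 20
Reactants: 31 allyl propargyl ether
Product: 32 (R)-(D-aryl)[(2RS)-oxiran-2-yl]methyl 3-(B-aryl)prop-2-yn-1-yl ether
Conditions: mCPBA, NaHCO3, CH2Cl2, rt
Reagents that add atoms: 3-chloroperbenzoic acid (mCPBA), OOC(=O)c1cccc(Cl)c1
Why: Prilezhaev epoxidation of the only alkene; peracids react with alkynes far more slowly, which is why the second unsaturation is still an alkyne here. Both epoxide epimers are used, since that carbon becomes a radical in step 22 (the descriptor of C7′ changes to R only through the priority rules).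

Step 21
Reactants: 32 epoxy propargyl ether
Product: 33 (R)-(D-aryl)[(2RS)-oxiran-2-yl]methyl (Z)-3-(B-aryl)prop-2-en-1-yl ether
Conditions: H2 (1 atm), Pd/CaCO3 poisoned with Pb(OAc)2, quinoline, EtOAc, rt
Reagents that add atoms: none
Why: Lindlar semi-hydrogenation, syn addition giving the Z styrenyl alkene that serves as radical acceptor; the poisoned catalyst leaves the benzyl ethers and the epoxide alone.

Step 22
Reactants: 33 epoxy allyl ether
Product: 35 (1S,3aR,4S,6aR)-1-(B-aryl)-4-(D-aryl)tetrahydro-1H,3H-furo[3,4-c]furan, via benzylic iodide 34 (not isolated)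
Conditions: Cp2TiCl2, Zn dust, THF, rt (forms Cp2TiCl); slow addition of 33; then I2, rt
Reagents that add atoms: none
Why: Cp2TiCl opens the epoxide by single-electron transfer to the secondary radical at C8′ (titanium alkoxide on C9′), which closes 5-exo-trig onto the styrenyl alkene through a chair-like transition state with the aryl group on C7′ and the CH2OTi arm pseudo-equatorial, so that C7′ alone fixes C8′ and C8 (cis ring fusion, ring D aryl exo) and the epoxide epimers converge. The benzylic radical at C7 is taken up by a second Cp2TiCl, iodine turns the C–Ti bond into benzylic iodide 34, and the titanium alkoxide displaces it (5-exo-tet through the ion pair stabilised by the para oxygen) with the ring B aryl on the convex face. This is the trivalent-titanium radical cyclisation of epoxy cinnamyl ethers with iodine termination, a known way to exo,exo-furofuran lignans.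

Step 23
Reactants: 35 tris(TBS) furofuran
Product: 36 triol (35 with the three TBS groups replaced by H)
Conditions: Bu4NF, THF, 0 °C → rt
Reagents that add atoms: none
Why: Fluoride cleavage of the three silyl ethers, done while no base-sensitive carbonyl is present.

Step 24
Reactants: 36 triol
Product: 37 tribenzyl ether of the target (ketone)
Conditions: activated MnO2, CH2Cl2, rt
Reagents that add atoms: none
Why: Chemoselective oxidation of the benzylic secondary alcohol next to ring A; MnO2 leaves the two saturated primary alcohols untouched, and the neutral, heterogeneous conditions spare the newly enolisable α-carbon.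

Step 25
Reactants: 37 tribenzyl ether of the target
Product: 38 (2S)-3-hydroxy-1-(4-hydroxy-3-methoxyphenyl)-2-{2-hydroxy-5-[(1S,3aR,4S,6aR)-4-[(2S,3S)-2-(4-hydroxy-3-methoxyphenyl)-3-(hydroxymethyl)-7-methoxy-2,3-dihydro-1-benzofuran-5-yl]tetrahydro-1H,3H-furo[3,4-c]furan-1-yl]-3-methoxyphenyl}propan-1-one (CNP0174045.1)
Conditions: H2 (1 atm), Pd/C, EtOAc/THF, rt
Reagents that add atoms: none
Why: Hydrogenolysis of the three aryl benzyl ethers, which cleave much faster than the cyclic benzylic ethers and leave the aryl ketone unreduced at one atmosphere; the medium is neutral, so the α-carbon, the cis ring and the furofuran are not disturbed.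

## Compound list

1 | 3-methoxy-2-(trimethylsilyl)phenyl trifluoromethanesulfonate | COc1cccc(OS(=O)(=O)C(F)(F)F)c1[Si](C)(C)C | starting material
2 | methyl acetoacetate | CC(=O)CC(=O)OC | starting material
3 | 3-methoxybenzyne | COC1=CC=CC#C1 | intermediate (not isolated)
4 | cesium alkoxide of methyl 8-hydroxy-2-methoxy-8-methylbicyclo[4.2.0]octa-1,3,5-triene-7-carboxylate | COC(=O)C1c2cccc(OC)c2C1(C)[O-].[Cs+] | intermediate (not isolated)
5 | methyl 2-(2-acetyl-3-methoxyphenyl)acetate | COC(=O)Cc1cccc(OC)c1C(C)=O | intermediate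
6 | methyl 2-(2-acetoxy-3-methoxyphenyl)acetate | COC(=O)Cc1cccc(OC)c1OC(C)=O | intermediate
7 | methyl 2-(2-hydroxy-3-methoxyphenyl)acetate | COC(=O)Cc1cccc(OC)c1O | intermediate
8 | methyl 2-(5-bromo-2-hydroxy-3-methoxyphenyl)acetate | COC(=O)Cc1cc(Br)cc(OC)c1O | intermediate
9 | [4-(benzyloxy)-3-methoxyphenyl]methanol | COc1cc(CO)ccc1OCc1ccccc1 | starting material
10 | methyl 2-(2-{[4-(benzyloxy)-3-methoxyphenyl]methoxy}-5-bromo-3-methoxyphenyl)acetate | COC(=O)Cc1cc(Br)cc(OC)c1OCc1ccc(OCc2ccccc2)c(OC)c1 | intermediate
11 | methyl 2-(2-{[4-(benzyloxy)-3-methoxyphenyl]methoxy}-5-bromo-3-methoxyphenyl)-2-diazoacetate | COC(=O)C(=[N+]=[N-])c1cc(Br)cc(OC)c1OCc1ccc(OCc2ccccc2)c(OC)c1 | intermediate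
12 | methyl (2S,3R)-2-[4-(benzyloxy)-3-methoxyphenyl]-5-bromo-7-methoxy-2,3-dihydro-1-benzofuran-3-carboxylate (cis) | Brc1cc(OC)c2c(c1)[C@@H](C(=O)OC)[C@@H](c1ccc(OCc3ccccc3)c(OC)c1)O2 | intermediate
13 | [(2S,3S)-2-[4-(benzyloxy)-3-methoxyphenyl]-5-bromo-7-methoxy-2,3-dihydro-1-benzofuran-3-yl]methanol (cis) | Brc1cc(OC)c2c(c1)[C@@H](CO)[C@@H](c1ccc(OCc3ccccc3)c(OC)c1)O2 | intermediate
14 | (2S,3S)-2-[4-(benzyloxy)-3-methoxyphenyl]-5-bromo-3-[(TBS-oxy)methyl]-7-methoxy-2,3-dihydro-1-benzofuran (D-aryl bromide) | Brc1cc(OC)c2c(c1)[C@@H](CO[Si](C)(C)C(C)(C)C)[C@@H](c1ccc(OCc3ccccc3)c(OC)c1)O2 | intermediate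
15 | (E)-3-(tributylstannyl)prop-2-en-1-ol | CCCC[Sn](CCCC)(CCCC)/C=C/CO | starting material
16 | (E)-3-(D-aryl)prop-2-en-1-ol | OC/C=C/c1cc(OC)c2c(c1)[C@@H](CO[Si](C)(C)C(C)(C)C)[C@@H](c1ccc(OCc3ccccc3)c(OC)c1)O2 | intermediate
17 | tert-butyl (E)-3-(D-aryl)prop-2-en-1-yl carbonate | CC(C)(C)OC(=O)OC/C=C/c1cc(OC)c2c(c1)[C@@H](CO[Si](C)(C)C(C)(C)C)[C@@H](c1ccc(OCc3ccccc3)c(OC)c1)O2 | intermediate
18 | methyl 2-[2-(benzyloxy)-5-bromo-3-methoxyphenyl]acetate | COC(=O)Cc1cc(Br)cc(OC)c1OCc1ccccc1 | intermediate
19 | 2-[2-(benzyloxy)-5-bromo-3-methoxyphenyl]acetic acid | OC(=O)Cc1cc(Br)cc(OC)c1OCc1ccccc1 | intermediate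
20 | (R)-4-benzyl-1,3-oxazolidin-2-one | O=C1N[C@H](Cc2ccccc2)CO1 | starting material
21 | mixed anhydride of 19 with pivalic acid | CC(C)(C)C(=O)OC(=O)Cc1cc(Br)cc(OC)c1OCc1ccccc1 | intermediate (not isolated)
22 | (R)-4-benzyl-3-{2-[2-(benzyloxy)-5-bromo-3-methoxyphenyl]acetyl}-1,3-oxazolidin-2-one | O=C(Cc1cc(Br)cc(OC)c1OCc1ccccc1)N1[C@H](Cc2ccccc2)COC1=O | intermediate
23 | 4-(benzyloxy)-3-methoxybenzaldehyde | COc1cc(C=O)ccc1OCc1ccccc1 | starting material
24 | (Z)-dibutylboron enolate of 22 | CCCCB(CCCC)O/C(=C\c1cc(Br)cc(OC)c1OCc1ccccc1)N1[C@H](Cc2ccccc2)COC1=O | intermediate (not isolated)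
25 | (R)-4-benzyl-3-{(2R,3R)-2-[2-(benzyloxy)-5-bromo-3-methoxyphenyl]-3-[4-(benzyloxy)-3-methoxyphenyl]-3-hydroxypropanoyl}-1,3-oxazolidin-2-one | O=C([C@H](c1cc(Br)cc(OC)c1OCc1ccccc1)[C@@H](O)c1ccc(OCc2ccccc2)c(OC)c1)N1[C@H](Cc2ccccc2)COC1=O | intermediate
26 | (1R,2S)-1-[4-(benzyloxy)-3-methoxyphenyl]-2-[2-(benzyloxy)-5-bromo-3-methoxyphenyl]propane-1,3-diol | OC[C@H](c1cc(Br)cc(OC)c1OCc1ccccc1)[C@@H](O)c1ccc(OCc2ccccc2)c(OC)c1 | intermediate
27 | bis(TBS) ether of 26 (B-aryl bromide) | CC(C)(C)[Si](C)(C)OC[C@H](c1cc(Br)cc(OC)c1OCc1ccccc1)[C@@H](O[Si](C)(C)C(C)(C)C)c1ccc(OCc2ccccc2)c(OC)c1 | intermediate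
28 | prop-2-yn-1-ol | C#CCO | starting material
29 | 3-(B-aryl)prop-2-yn-1-ol | CC(C)(C)[Si](C)(C)OC[C@H](c1cc(C#CCO)cc(OC)c1OCc1ccccc1)[C@@H](O[Si](C)(C)C(C)(C)C)c1ccc(OCc2ccccc2)c(OC)c1 | intermediate
30 | copper alkoxide of 29 (monovalent copper) | CC(C)(C)[Si](C)(C)OC[C@H](c1cc(C#CCO[Cu])cc(OC)c1OCc1ccccc1)[C@@H](O[Si](C)(C)C(C)(C)C)c1ccc(OCc2ccccc2)c(OC)c1 | intermediate (not isolated)
31 | (1S)-1-(D-aryl)prop-2-en-1-yl 3-(B-aryl)prop-2-yn-1-yl ether | CC(C)(C)[Si](C)(C)OC[C@H](c1cc(C#CCO[C@@H](C=C)c2cc(OC)c3c(c2)[C@@H](CO[Si](C)(C)C(C)(C)C)[C@@H](c2ccc(OCc4ccccc4)c(OC)c2)O3)cc(OC)c1OCc1ccccc1)[C@@H](O[Si](C)(C)C(C)(C)C)c1ccc(OCc2ccccc2)c(OC)c1 | intermediate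
32 | (R)-(D-aryl)[(2RS)-oxiran-2-yl]methyl 3-(B-aryl)prop-2-yn-1-yl ether | CC(C)(C)[Si](C)(C)OC[C@H](c1cc(C#CCO[C@@H](C5CO5)c2cc(OC)c3c(c2)[C@@H](CO[Si](C)(C)C(C)(C)C)[C@@H](c2ccc(OCc4ccccc4)c(OC)c2)O3)cc(OC)c1OCc1ccccc1)[C@@H](O[Si](C)(C)C(C)(C)C)c1ccc(OCc2ccccc2)c(OC)c1 | intermediate
33 | (R)-(D-aryl)[(2RS)-oxiran-2-yl]methyl (Z)-3-(B-aryl)prop-2-en-1-yl ether | CC(C)(C)[Si](C)(C)OC[C@H](c1cc(/C=C\CO[C@@H](C5CO5)c2cc(OC)c3c(c2)[C@@H](CO[Si](C)(C)C(C)(C)C)[C@@H](c2ccc(OCc4ccccc4)c(OC)c2)O3)cc(OC)c1OCc1ccccc1)[C@@H](O[Si](C)(C)C(C)(C)C)c1ccc(OCc2ccccc2)c(OC)c1 | intermediate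
34 | [(2S,3R,4R)-2-(D-aryl)-4-[(B-aryl)iodomethyl]tetrahydrofuran-3-yl]methanol, present in the flask as its titanium alkoxide (drawn as the alcohol; iodide carbon not defined) | CC(C)(C)[Si](C)(C)OC[C@H](c1cc(C(I)[C@H]2CO[C@H](c3cc(OC)c4c(c3)[C@@H](CO[Si](C)(C)C(C)(C)C)[C@@H](c3ccc(OCc5ccccc5)c(OC)c3)O4)[C@H]2CO)cc(OC)c1OCc1ccccc1)[C@@H](O[Si](C)(C)C(C)(C)C)c1ccc(OCc2ccccc2)c(OC)c1 | intermediate (not isolated)
35 | (1S,3aR,4S,6aR)-1-(B-aryl)-4-(D-aryl)tetrahydro-1H,3H-furo[3,4-c]furan | CC(C)(C)[Si](C)(C)OC[C@H](c1cc([C@H]2OC[C@H]3[C@@H]2CO[C@@H]3c2cc(OC)c3c(c2)[C@@H](CO[Si](C)(C)C(C)(C)C)[C@@H](c2ccc(OCc4ccccc4)c(OC)c2)O3)cc(OC)c1OCc1ccccc1)[C@@H](O[Si](C)(C)C(C)(C)C)c1ccc(OCc2ccccc2)c(OC)c1 | intermediate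
36 | triol: 35 with the three TBS groups replaced by H | OC[C@H](c1cc([C@H]2OC[C@H]3[C@@H]2CO[C@@H]3c2cc(OC)c3c(c2)[C@@H](CO)[C@@H](c2ccc(OCc4ccccc4)c(OC)c2)O3)cc(OC)c1OCc1ccccc1)[C@@H](O)c1ccc(OCc2ccccc2)c(OC)c1 | intermediate
37 | tribenzyl ether of the target (rings A, B and E as benzyl ethers; α-carbon S) | COc1cc(C(=O)[C@H](CO)c2cc([C@H]3OC[C@H]4[C@@H]3CO[C@@H]4c3cc(OC)c4c(c3)[C@@H](CO)[C@@H](c3ccc(OCc5ccccc5)c(OC)c3)O4)cc(OC)c2OCc2ccccc2)ccc1OCc1ccccc1 | intermediate
38 | CNP0174045.1, named in step 25 | COc1cc(C(=O)[C@H](CO)c2cc([C@H]3OC[C@H]4[C@@H]3CO[C@@H]4c3cc(OC)c4c(c3)[C@@H](CO)[C@@H](c3ccc(O)c(OC)c3)O4)cc(OC)c2O)ccc1O | target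

## Step count and uncertain steps

Total: 25 steps. Longest linear sequence: 18 steps (steps 1–4, 5–11, 19–25; the branch through steps 12–18 is equally long).

**Step 1 (key step).** The most likely failure is that the adduct of enolate and aryne is protonated before it closes onto the ketone, giving simple α-arylation, or that product 5 is arylated a second time. Closure is slowed because the aryl anion sits between the methoxy group and the new substituent. Fallback without an aryne: it sets out from methyl acetoacetate 2 and comes back at 10 and at 18. Purchased 4-bromo-2-methoxyphenol F1 is iodinated at its only free position ortho to the hydroxyl (N-iodosuccinimide) to give 4-bromo-2-iodo-6-methoxyphenol F2. Benzylation gives 2-(benzyloxy)-5-bromo-1-iodo-3-methoxybenzene F3, and Mitsunobu coupling of F2 with 9 gives 2-{[4-(benzyloxy)-3-methoxyphenyl]methoxy}-5-bromo-1-iodo-3-methoxybenzene F4. Copper-catalysed arylation of 2 at the iodide (CuI, 2-picolinic acid, Cs2CO3, dioxane, 70 °C), with loss of the acetyl group by retro-Claisen cleavage in the same flask, turns F3 into 18 and F4 into 10.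

**Step 22.** The radical at C8′ may be reduced by a second Cp2TiCl before it cyclises (deoxygenation), or the benzylic radical may be reduced rather than iodinated, leaving a monocyclic benzyl tetrahydrofuran. The second closure could also lose facial control, because it runs through an ion pair. Fallback by the lactone route, all known chemistry: it sets out from 14 (through aldehyde F6 of the fallback to step 19) and from 27 and comes back at 35. Bromide 27 is formylated (n-BuLi, then DMF) to aldehyde F9, and F6 is turned into its 1,3-dithiane F10 (propane-1,3-dithiol, cat. I2). Lithiated F10 adds to (5R)-5-[(1R,2S,5R)-menthyloxy]furan-2(5H)-one trans to the menthyloxy group, and the enolate is trapped by F9 to give the trans,trans lactone adduct F11 (3S,4R,5R; carbinol epimers). Hg(ClO4)2 with CaCO3 frees the ketone F12, LiAlH4 gives the tetraol F13, and MsCl in pyridine closes both tetrahydrofuran rings to 35.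

**Step 19.** The hindered copper alkoxide may react slowly, so that the linear ether grows or the allyl complex loses a proton to a diene; slow turnover can also lower the enantiomeric purity. Fallback by carbonyl addition and Williamson etherification: it sets out from 14 and 29 and comes back at 31. Bromide 14 is formylated (n-BuLi, then DMF) to the D-aryl aldehyde F6. Enantioselective addition of divinylzinc under a chiral amino-alcohol ligand gives (S)-1-(D-aryl)prop-2-en-1-ol F7. Alcohol 29 is converted (CBr4, PPh3) into the propargylic bromide F8, and the sodium alkoxide of F7 (NaH, THF, 0 °C) is alkylated with F8 to give 31.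

**Step 7.** The extra methoxy group next to the benzyloxy oxygen may change how the benzyl ether sits in the catalyst pocket, lowering enantioselectivity and, to a lesser degree, the cis preference; azine formation from the diazo ester is a minor risk. Fallback by resolution: it sets out from 13 of insufficient enantiomeric purity and comes back at pure 13. The alcohol is esterified with (S)-2-methoxy-2-phenylacetic acid (DCC, DMAP), the (S)-2-methoxy-2-phenylacetate of 13, F5, is separated from its diastereomer by crystallisation or chromatography, and methanolysis (K2CO3, MeOH) returns 13.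

**Step 24.** Oxidation at the hindered carbinol may be slow, and long contact with the oxide surface may cause partial dehydration or epimerisation of the β-hydroxy ketone. Fallback by protection, oxidation and deprotection: it sets out from 36 and comes back at 37. The two primary hydroxyls are silylated selectively (TBSCl, imidazole, 0 °C) to the bis(TBS) ether F14, Dess–Martin periodinane buffered with NaHCO3 gives the ketone F15, and HF·pyridine buffered with pyridine removes the silyl groups to give 37.

## Further compounds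

F1 | step 1 | 4-bromo-2-methoxyphenol (purchased) | COc1cc(Br)ccc1O
F2 | step 1 | 4-bromo-2-iodo-6-methoxyphenol | COc1cc(Br)cc(I)c1O
F3 | step 1 | 2-(benzyloxy)-5-bromo-1-iodo-3-methoxybenzene | COc1cc(Br)cc(I)c1OCc1ccccc1
F4 | step 1 | 2-{[4-(benzyloxy)-3-methoxyphenyl]methoxy}-5-bromo-1-iodo-3-methoxybenzene | COc1cc(Br)cc(I)c1OCc1ccc(OCc2ccccc2)c(OC)c1
F5 | step 7 | (S)-2-methoxy-2-phenylacetate of 13 | CO[C@H](C(=O)OC[C@@H]1c2cc(Br)cc(OC)c2O[C@@H]1c1ccc(OCc2ccccc2)c(OC)c1)c1ccccc1
F6 | step 19 | D-aryl aldehyde | O=Cc1cc(OC)c2c(c1)[C@@H](CO[Si](C)(C)C(C)(C)C)[C@@H](c1ccc(OCc3ccccc3)c(OC)c1)O2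
F7 | step 19 | (S)-1-(D-aryl)prop-2-en-1-ol | O[C@@H](C=C)c1cc(OC)c2c(c1)[C@@H](CO[Si](C)(C)C(C)(C)C)[C@@H](c1ccc(OCc3ccccc3)c(OC)c1)O2
F8 | step 19 | 3-(B-aryl)prop-2-yn-1-yl bromide | CC(C)(C)[Si](C)(C)OC[C@H](c1cc(C#CCBr)cc(OC)c1OCc1ccccc1)[C@@H](O[Si](C)(C)C(C)(C)C)c1ccc(OCc2ccccc2)c(OC)c1
F9 | step 22 | B-aryl aldehyde | CC(C)(C)[Si](C)(C)OC[C@H](c1cc(C=O)cc(OC)c1OCc1ccccc1)[C@@H](O[Si](C)(C)C(C)(C)C)c1ccc(OCc2ccccc2)c(OC)c1
F10 | step 22 | 2-(D-aryl)-1,3-dithiane | C1CSC(SC1)c1cc(OC)c2c(c1)[C@@H](CO[Si](C)(C)C(C)(C)C)[C@@H](c1ccc(OCc3ccccc3)c(OC)c1)O2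
F11 | step 22 | (3S,4R,5R)-3-[(B-aryl)hydroxymethyl]-4-[2-(D-aryl)-1,3-dithian-2-yl]-5-[(1R,2S,5R)-menthyloxy]dihydrofuran-2(3H)-one | CC(C)(C)[Si](C)(C)OC[C@H](c1cc(C(O)[C@H]3C(=O)O[C@@H](O[C@@H]4C[C@H](C)CC[C@H]4C(C)C)[C@@H]3C3(SCCCS3)c3cc(OC)c4c(c3)[C@@H](CO[Si](C)(C)C(C)(C)C)[C@@H](c3ccc(OCc5ccccc5)c(OC)c3)O4)cc(OC)c1OCc1ccccc1)[C@@H](O[Si](C)(C)C(C)(C)C)c1ccc(OCc2ccccc2)c(OC)c1
F12 | step 22 | ketone from F11 (dithiane replaced by C=O) | CC(C)(C)[Si](C)(C)OC[C@H](c1cc(C(O)[C@H]3C(=O)O[C@@H](O[C@@H]4C[C@H](C)CC[C@H]4C(C)C)[C@@H]3C(=O)c3cc(OC)c4c(c3)[C@@H](CO[Si](C)(C)C(C)(C)C)[C@@H](c3ccc(OCc5ccccc5)c(OC)c3)O4)cc(OC)c1OCc1ccccc1)[C@@H](O[Si](C)(C)C(C)(C)C)c1ccc(OCc2ccccc2)c(OC)c1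
F13 | step 22 | (2R,3R)-1-(B-aryl)-4-(D-aryl)-2,3-bis(hydroxymethyl)butane-1,4-diol (carbinol epimers) | CC(C)(C)[Si](C)(C)OC[C@H](c1cc(C(O)[C@@H](CO)[C@H](CO)C(O)c3cc(OC)c4c(c3)[C@@H](CO[Si](C)(C)C(C)(C)C)[C@@H](c3ccc(OCc5ccccc5)c(OC)c3)O4)cc(OC)c1OCc1ccccc1)[C@@H](O[Si](C)(C)C(C)(C)C)c1ccc(OCc2ccccc2)c(OC)c1
F14 | step 24 | 36 with both primary hydroxyls as TBS ethers | CC(C)(C)[Si](C)(C)OC[C@H](c1cc([C@H]2OC[C@H]3[C@@H]2CO[C@@H]3c2cc(OC)c3c(c2)[C@@H](CO[Si](C)(C)C(C)(C)C)[C@@H](c2ccc(OCc4ccccc4)c(OC)c2)O3)cc(OC)c1OCc1ccccc1)[C@@H](O)c1ccc(OCc2ccccc2)c(OC)c1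
F15 | step 24 | 37 with both primary hydroxyls as TBS ethers | COc1cc(C(=O)[C@H](CO[Si](C)(C)C(C)(C)C)c2cc([C@H]3OC[C@H]4[C@@H]3CO[C@@H]4c3cc(OC)c4c(c3)[C@@H](CO[Si](C)(C)C(C)(C)C)[C@@H](c3ccc(OCc5ccccc5)c(OC)c3)O4)cc(OC)c2OCc2ccccc2)ccc1OCc1ccccc1
A1 | alternative 1 | all-trans 1,2-diaryl cyclobutane with 1-methylimidazol-2-yl ketone and silyloxymethyl groups | COc1cc([C@@H]2[C@@H](CO[Si](C)(C)C(C)(C)C)[C@H](C(=O)c3nccn3C)[C@H]2c2cc(OC)c3c(c2)[C@@H](CO[Si](C(C)C)(C(C)C)C(C)C)[C@@H](c2ccc(OCc4ccccc4)c(OC)c2)O3)cc(Br)c1OCc1ccccc1
A2 | alternative 1 | ring D (E)-cinnamoyl 1-methylimidazole | Cn1ccnc1C(=O)/C=C/c1cc(OC)c2c(c1)[C@@H](CO[Si](C(C)C)(C(C)C)C(C)C)[C@@H](c1ccc(OCc3ccccc3)c(OC)c1)O2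
A3 | alternative 1 | ring B (E)-cinnamyl tert-butyldimethylsilyl ether | COc1cc(/C=C/CO[Si](C)(C)C(C)(C)C)cc(Br)c1OCc1ccccc1
A4 | alternative 2 | methyl cis-(2S,3R)-2-[4-(benzyloxy)-3-methoxyphenyl]-5-bromo-7-methoxy-2,3-dihydro-1-benzofuran-3-carboxylate (same as 12) | Brc1cc(OC)c2c(c1)[C@@H](C(=O)OC)[C@@H](c1ccc(OCc3ccccc3)c(OC)c1)O2
A5 | alternative 2 | ring D aryldiazoacetate with the ring E benzyl ether (same as 11) | COC(=O)C(=[N+]=[N-])c1cc(Br)cc(OC)c1OCc1ccc(OCc2ccccc2)c(OC)c1
A6 | alternative 3 | exo,exo-diaryl furofuran with bromophenol ring B and tosylated ring E | COc1cc([C@H]2OC[C@H]3[C@@H]2CO[C@@H]3c2cc(OC)c3c(c2)[C@@H](CO[Si](C(C)C)(C(C)C)C(C)C)[C@@H](c2ccc(OS(=O)(=O)c4ccc(C)cc4)c(OC)c2)O3)cc(Br)c1O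
A7 | alternative 3 | (2R,3R)-threo-dibenzylbutane-1,4-diol with bromophenol ring B and tosylated ring E | OC[C@H](Cc1cc(OC)c(O)c(Br)c1)[C@H](CO)Cc1cc(OC)c2c(c1)[C@@H](CO[Si](C(C)C)(C(C)C)C(C)C)[C@@H](c1ccc(OS(=O)(=O)c3ccc(C)cc3)c(OC)c1)O2
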